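## Retrosynthetic overview
1. 2,3-Dehydrosilybin B ⇒ the same trans-benzodioxane with C-9 at the acyl level, bound to Oppolzer's (2R)-sultam. Reductive removal of the auxiliary gives the CH2OH group.
2. The dioxane ring is the only ring formed. It arises in one pot by phenoxyl-radical 8–O–4′ cross-coupling of unprotected quercetin with N-feruloyl sultam, followed by closure of 3′-OH onto the p-quinone methide (C7–O3′). This is the plant bond order, with a chiral controller next to C-8.
3. N-Feruloyl sultam ⇒ ferulic acid + (−)-bornane-10,2-sultam.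
4. Rings A/C/B are bought intact as quercetin. Within the new ring, O4′–C8 forms first and sets the absolute configuration. O3′–C7 forms second and sets the trans relationship.

Assumption: the (2R)-sultam directs bond formation to the Cα-Re face of the feruloyl radical. This follows the thermal/radical model for N-enoyl bornanesultams (C=O anti to SO2, s-cis enoyl, approach anti to the pseudo-axial S=O). If experiment shows the opposite sense, the equally available (2S)-sultam is used and nothing else changes.

## Route

Step 1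
Reactants: 1 (E)-ferulic acid; 2 pivaloyl chloride; 3 (−)-(2R)-bornane-10,2-sultam
Product: 5 (2R)-N-[(E)-feruloyl]bornane-10,2-sultam, via feruloyl pivaloyl mixed anhydride 4 (not isolated)
Conditions: 1, Et3N (2.5 equiv), 2 (1.0 equiv), THF, −20 °C, 1 h; then LiCl (1.1 equiv), 3 (0.9 equiv), −20 °C → rt, 12 h
Reagents that add atoms: none
Why: Mixed-anhydride N-acylation (LiCl/Et3N imide formation), in which the fully ionised carboxylate of 1 takes up the single equivalent of 2 at −20 °C much faster than the un-ionised, DMAP-free phenol, the lithium-activated sultam nitrogen then attacks the unhindered cinnamoyl carbonyl of 4 rather than the neopentyl one, and no stereocentre is created, so the E-alkene and the sultam stereocentres are carried through unchanged.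

Step 2
Reactants: 5 (2R)-N-[(E)-feruloyl]bornane-10,2-sultam; 6 quercetin
Product: 8 N-{[(2R,3S)-3-(4-hydroxy-3-methoxyphenyl)-6-(3,5,7-trihydroxy-4-oxo-4H-chromen-2-yl)-2,3-dihydro-1,4-benzodioxin-2-yl]carbonyl}-(2R)-bornane-10,2-sultam (trans), via p-quinone methide 7 (not isolated)
Conditions: 5 (1.2 equiv), Ag2O (1.5 equiv), acetone–toluene 2:1, 0 °C → rt, dark, Ar; 6 (1.0 equiv) in acetone added over 6 h; SiO2, then recrystallisation to one diastereomer
Reagents that add atoms: none
Why: Proposed new method: Ag2O turns both phenols into phenoxyl radicals, the persistent, nucleophilic quercetin 4′-O semiquinone (4′-OH is the most acidic and weakest B-ring O–H because it is para-conjugated to the chromone) cross-couples with the transient, electrophilic α-acyl C-8 of the feruloyl radical on the Cα-Re face left open by the sultam and so sets C-2 as R, the adjacent 3′-OH then adds to C-7 of 7 in a chair-like, reversible oxa-1,6-addition that places aryl and acyl trans-diequatorial (C-3 = S), the closest known reactions are the Ag2O coupling of catechol flavonoids with coniferyl alcohol to racemic benzodioxanes and the sultam-controlled 8–5′ oxidative dimerisation of N-feruloyl sultams (about 80% ee after auxiliary removal), and any minor stereo- or 3′-O-regioisomer is a diastereomeric or constitutionally different crystalline N-acyl sultam that is removed here.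

Step 3
Reactants: 8 trans-(2R,3S)-acyl sultam
Product: 10 2,3-dehydrosilybin B, via aldehyde 9 (not isolated)
Conditions: LiBH4 (6 equiv), THF, 0 °C → rt, Ar; then 1 M HCl, MeOH co-evaporation
Reagents that add atoms: none
Why: Reductive cleavage of an N-acyl sultam (imide → aldehyde → primary alcohol), in which the α-aryloxy imide carbonyl is by far the most electrophilic C=O, the flavonol carbonyl is a vinylogous ester further deactivated as its lithium phenoxide (flavonols, unlike flavanones, are inert to borohydride), 9 is reduced faster than it enolises so C-2 keeps its geometry (the descriptor changes from R to S by CIP priority only), and C-3 is not touched.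

## Compound list
1 | (E)-ferulic acid | COc1cc(/C=C/C(=O)O)ccc1O | starting material
2 | pivaloyl chloride | CC(C)(C)C(=O)Cl | starting material
3 | (−)-(2R)-bornane-10,2-sultam, (1S,2R,4R) | CC1(C)[C@@H]2CC[C@]13CS(=O)(=O)N[C@@H]3C2 | starting material
4 | (E)-feruloyl pivaloyl mixed anhydride | COc1cc(/C=C/C(=O)OC(=O)C(C)(C)C)ccc1O | intermediate
5 | (2R)-N-[(E)-feruloyl]bornane-10,2-sultam | COc1cc(/C=C/C(=O)N2[C@@H]3C[C@H]4CC[C@]3(CS2(=O)=O)C4(C)C)ccc1O | intermediate
6 | quercetin | O=c1c(O)c(-c2ccc(O)c(O)c2)oc2cc(O)cc(O)c12 | starting material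
7 | (8R)-8–O–4′ p-quinone methide: quercetin 4′-O bound to Cα of the acyl sultam, 3′-OH free, exocyclic C=C geometry undefined | COC1=CC(=C[C@@H](Oc2ccc(-c3oc4cc(O)cc(O)c4c(=O)c3O)cc2O)C(=O)N5[C@@H]6C[C@H]7CC[C@]6(CS5(=O)=O)C7(C)C)C=CC1=O | intermediate
8 | trans-(2R,3S)-2-acyl-3-aryl-1,4-benzodioxane N-acyl (2R)-sultam (full name in step 2) | COc1cc([C@@H]2Oc3cc(-c4oc5cc(O)cc(O)c5c(=O)c4O)ccc3O[C@H]2C(=O)N6[C@@H]7C[C@H]8CC[C@]7(CS6(=O)=O)C8(C)C)ccc1O | intermediate
9 | (2R,3S)-3-(4-hydroxy-3-methoxyphenyl)-6-(3,5,7-trihydroxy-4-oxo-4H-chromen-2-yl)-2,3-dihydro-1,4-benzodioxine-2-carbaldehyde | COc1cc([C@@H]2Oc3cc(-c4oc5cc(O)cc(O)c5c(=O)c4O)ccc3O[C@H]2C=O)ccc1O | intermediate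
10 | 2,3-dehydrosilybin B, 2-[(2S,3S)-3-(4-hydroxy-3-methoxyphenyl)-2-(hydroxymethyl)-2,3-dihydro-1,4-benzodioxin-6-yl]-3,5,7-trihydroxy-4H-chromen-4-one | COc1cc([C@@H]2Oc3cc(-c4oc5cc(O)cc(O)c5c(=O)c4O)ccc3O[C@H]2CO)ccc1O | target

## Totals and risks
Total step count: 3. Longest linear sequence: 3.

**Step 2 (highest risk).**
- Failure modes:
  - Quercetin is oxidised more easily than 5. Its o-quinone can tautomerise through the 3-enol, dimerise or degrade before cross-coupling occurs.
  - 8–5′ homodimerisation of 5 and 3′-O regioisomers also compete.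
- Fallback: it sets out from 5 and comes back at 8.
  - 5 is coupled (Ag2O, acetone–toluene) with commercial (+)-(2R,3R)-taxifolin instead of quercetin. Its catechol is not conjugated to an enol, and it is the best-behaved partner for this type of coupling.
  - The reaction runs through the taxifolin-derived p-quinone methide F2 to the silybin B-type acyl sultam F3.
  - C2–C3 is then dehydrogenated (I2, KOAc, AcOH, 90 °C) to the flavonol 8. Coupling therefore comes before flavonol formation.

**Step 1.**
- Failure mode: the free phenol may be acylated by 2 or by 4, giving pivalate or oligomeric ferulate esters.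
- Fallback: it sets out from 3 and comes back at 5.
  - 3 is acylated with acryloyl chloride (NaH, toluene, 0 °C) to N-acryloyl-(2R)-bornane-10,2-sultam F1.
  - The aryl–vinyl bond is then made by Heck arylation with 4-iodo-2-methoxyphenol (Pd(OAc)2, P(o-tol)3, Et3N, MeCN, 80 °C).
  - The phenol never meets an activated acyl donor, and the E-alkene 5 results directly.

**Step 3.**
- Failure modes:
  - The lithium polyphenoxide of 8 may be insoluble.
  - The 4-phenoxide can open the dioxane to a quinone methide that hydride traps.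
  - Phenoxide base may epimerise or eliminate at C-2 before reduction.
- Fallback: it sets out from 8 and comes back at 10.
  - All four acidic OH groups are capped with N,O-bis(trimethylsilyl)acetamide (THF, 50 °C) to give the tetrakis(trimethylsilyl) ether of 8 F4. This compound is neutral and cannot form a quinone methide.
  - LiBH4 (2.5 equiv, THF, 0 °C) takes it through the silylated aldehyde F5 to the silylated primary alcohol F6.
  - 1 M HCl/THF strips the silyl groups to give 10.

## Further compounds
F1 | step 1 | N-acryloyl-(2R)-bornane-10,2-sultam | C=CC(=O)N1[C@@H]2C[C@H]3CC[C@]2(CS1(=O)=O)C3(C)C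
F2 | step 2 | taxifolin-derived (8R) p-quinone methide | COC1=CC(=C[C@@H](Oc2ccc([C@H]3Oc4cc(O)cc(O)c4C(=O)[C@@H]3O)cc2O)C(=O)N5[C@@H]6C[C@H]7CC[C@]6(CS5(=O)=O)C7(C)C)C=CC1=O
F3 | step 2 | silybin B-type acyl sultam, flavanonol (2R,3R), dioxane (2R,3S) | COc1cc([C@@H]2Oc3cc([C@H]4Oc5cc(O)cc(O)c5C(=O)[C@@H]4O)ccc3O[C@H]2C(=O)N6[C@@H]7C[C@H]8CC[C@]7(CS6(=O)=O)C8(C)C)ccc1O
F4 | step 3 | tetrakis(trimethylsilyl) ether of 8 | COc1cc([C@@H]2Oc3cc(-c4oc5cc(O[Si](C)(C)C)cc(O[Si](C)(C)C)c5c(=O)c4O[Si](C)(C)C)ccc3O[C@H]2C(=O)N6[C@@H]7C[C@H]8CC[C@]7(CS6(=O)=O)C8(C)C)ccc1O[Si](C)(C)C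
F5 | step 3 | tetrakis(trimethylsilyl) ether of aldehyde 9 | COc1cc([C@@H]2Oc3cc(-c4oc5cc(O[Si](C)(C)C)cc(O[Si](C)(C)C)c5c(=O)c4O[Si](C)(C)C)ccc3O[C@H]2C=O)ccc1O[Si](C)(C)C
F6 | step 3 | 3,5,7,4''-tetrakis(trimethylsilyl) ether of 10 | COc1cc([C@@H]2Oc3cc(-c4oc5cc(O[Si](C)(C)C)cc(O[Si](C)(C)C)c5c(=O)c4O[Si](C)(C)C)ccc3O[C@H]2CO)ccc1O[Si](C)(C)C
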